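(The data come from a simulation from invented constants; scatter was added.)

A small charge of partner puts a lid on triple product, and the balance of that charge shows how near a flask stands to the lid.

all flasks: solid substrate 0.20 M

| charge | partner | remark | time |
|---|---|---|---|
| eta | 0.52 equiv | run made earlier |  |
| alpha | 3.6 equiv | run made earlier |  |
| red | 1.00 equiv |  | 40 min |
| green | 2.00 equiv |  | 40 min |
| teal | 4.00 equiv |  | 40 min |

| run | time / min | triple product / % | double product / % | solid substrate / % |
|---|---|---|---|---|
| eta | 3.00 | 0 | 2 | 96 |
| eta | 5.00 | 0 | 0 | 94 |
| eta | 8.00 | 2 | 2 | 94 |
| eta | 12.0 | 2 | 2 | 92 |
| eta | 15.0 | 2 | 1 | 90 |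
| eta | 25.0 | 2 | 2 | 87 |
| eta | 40.0 | 5 | 1 | 81 |
| alpha | 6.00 | 0 | 0 | 96 |
| alpha | 12.0 | 4 | 0 | 91 |
| alpha | 15.0 | 2 | 1 | 88 |
| alpha | 25.0 | 14 | 0 | 77 |
| alpha | 30.0 | 16 | 0 | 75 |
| alpha | 40.0 | 23 | 1 | 65 |

(readings scatter by 1.5 percentage points)

- percentages count the solid substrate that a species holds: one side product counts as two
- solid, in amounts per volume of the solution: solid substrate
- steps that have been proposed: first product -> decomposed reagent; starting material + partner -> first product; starting material + double product -> side product; partner + double product -> triple product; solid substrate <-> starting material; partner + first product -> double product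
- at the start none of the solid substrate is in solution

- final triple product, as a percentage of the solid substrate charged, for each flask in turn (red, green, teal)

1. In the proposed steps, partner adds to starting material, then to first product, then to double product. Each triple product has therefore taken 3 partners, and none of the proposed steps shows partner coming back.

2. Counted in fractions of the solid substrate charged, red's partner ceiling is 33.3%: the partner equivalents over 3. Partner is then the limiting reagent of red. In the alpha run the same division gives 120%, above the whole substrate charge, so there the ceiling is merely a yardstick.

3. The fill is triple product divided by the ceiling. The eta run has a ceiling of 17.3% and holds 5% at 40.0 min, a fill of 28.8%. The alpha run holds 23% at 40.0 min, a fill of 19.2%. Both are readings, each triple product good to 1.5 percentage points, and both stand below one.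

4. Red and green lie between these two charges, so this reckoning carries both fills over. Red comes to 6.39% to 9.59%, and green to 12.8% to 19.2%. Teal lies beyond alpha, so it takes alpha's fill and comes to 25.6%.

5. The forecast gives single values from “an apparent order of about 0.75”: 8.5%, 14% and 25%. Its red and green values lie inside these ranges, and its teal value lies below this reckoning's figure.

Red, green and teal give 6.65%, 14.7% and 24.1%, and the forecast stands within its tolerance.

    first product → decomposed reagent (k = 8.92 × 10⁻⁴ /s)
    starting material + partner → first product (k = 0.0152 /M/s)
    starting material + double product → side product (k = 0.0215 /M/s)
    partner + double product → triple product (k = 0.0287 /M/s)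
    solid substrate ⇌ starting material, rate k5*(cs5 - [starting material]) while solid is left; crystals form when [starting material] > cs5 (solubility = 17.0 mM, k = 0.00200 /s)
    partner + first product → double product (k = 0.00572 /M/s)

At 40.0 min, red still holds 65% of its partner, and its triple product fills 20.0% of the ceiling of 33.3%. Green at 400 min has 4.65% of its partner left, with triple product at 45.4%, which is 68.1% of that flask's ceiling of 66.7%, and decomposed reagent at 50.9%.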